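## The problem

Target 21 is (2R,3R)-5,6-dihydroxy-2-(3-hydroxy-4,5-dimethoxyphenyl)-3,7-dimethoxychroman-4-one, a 2,3-trans 3-O-methyl dihydroflavonol (flavanone numbering; ring A is the benzo ring, ring B the C2 aryl group, ring C the pyranone). Ring C has to be built between two electron-rich arenes, and ring A is substituted everywhere except C8. Seven oxygens must be sorted: methyl on O7, O4', O5' and the aliphatic O3; hydrogen on O5, O6 and O3'. O5 and O7 are mirror-related in any simple ring A precursor and differ in the target only through the peri relationship of O5 to the C4 carbonyl. There are two contiguous stereocentres, C2 and C3. Only C2 needs absolute control, because the C2 aryl group shields one face of C3 and the trans (diequatorial) isomer is also the more stable one. The weak points are the benzylic O1–C2 bond β to the ketone (a free enolate or strong base opens ring C to the chalcone and racemises C2), the enolisable C3, the easy dehydrogenation of 3-oxygenated flavanones to flavonols, and the air-sensitive 5,6-catechol, which should be freed last and without base. The feature exploited is that O1–C8a–C4a–C4 is an oxa-diene (an o-quinone methide) once C4 stands at the aldehyde oxidation level, while C2–C3 with ring B is a styrene, so ring C is a hetero-[4+2] adduct.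

## Retrosynthesis

**21 from 20.** The two O–benzyl bonds (O6, O3') and the O5–methyl bond are cut last, all with BCl3. Benzyl marks the two oxygens that must differ from their methylated neighbours. The 5-O-methyl group is singled out by boron chelation to the C4 carbonyl. A 5-O-benzyl group would avoid the demethylation but would need an unsymmetrical ring A phenol and an ambiguous formylation. Precursor 20 carries no free phenol, so nothing air-sensitive is carried through the route.

**20 from 19 from 16.** The O3–methyl bond is cut back to trans-3-hydroxyflavanone 19, and the C3–O bond back to flavanone 16. Bringing the C3 oxygen in with the dienophile (a β-methoxystyrene) was considered and rejected: the polarity of an enol ether would place the aryl group at C3. The forward steps must add oxygen anti to the C2 aryl group and methylate an α-hydroxy ketone, in both cases without a free enolate.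

**16 from 15 from 14.** The C4 carbonyl is traced to flavan-4-ol 15 and then to the 4-methoxyflavan 14. C4 is benzylic to a ring with ortho and para oxygens, so the methyl ether is exchanged for hydroxyl under mild aqueous acid, and the C4 stereocentre is of no consequence.

**14 from 7 and 12.** C3–C4 and O1–C2 are cut together. This divides the skeleton into a ring A salicylaldehyde dimethyl acetal 7 and ring B styrene 12, which react through quinone methide 13. Cuts at C2–C3 (aldol), O1–C8a or C3–C4 alone need an open-chain precursor with preset stereocentres and a separate ring closure. Here two achiral arenes of similar size give ring C and C2 in one step. The forward reaction must deliver the aryl group at C2 (styrene polarity) and the absolute configuration at C2 (chiral Brønsted acid).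

**7 from 5, 4, 2 and 1.** The acetal comes from salicylaldehyde 5 and trimethyl orthoformate 6. The C4a–CHO bond is cut to phenol 4, whose two free positions are equivalent by symmetry, so formylation has one outcome. The phenol oxygen (O1) comes from the aldehyde carbon of benzyl ether 2 by Baeyer–Villiger oxidation through formate 3, and 2 from syringaldehyde 1.

**12 from 9 and 8.** The vinyl group comes from aldehyde 9 and phosphonium salt 10 (through ylide 11), and 9 from 3-hydroxy-4,5-dimethoxybenzaldehyde 8 by benzylation.

## Roads not taken

**Alternative 1:** The cut runs through C2–C3 and the C3–OMe bond of an open chain, with ring C closed afterwards at O1–C2. Forward, Rh2(OAc)4 converts ring A diazo ketone A1 into a carbene, methanol adds to give an oxonium ylide (C3–O bond), and the derived enol, bound to a chiral phosphoric acid, is trapped by aldehyde 9 (C2–C3 bond) to give syn aldol A2.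
- Merits: methanol supplies the C3 methoxy group, so neither the oxidation of step 10 nor the methylation of step 11 is needed. C4 is a ketone from the start, and both stereocentres arise in one convergent step. After its key step this road is shorter than the chosen one.
- Weak points: the ylide of a diazo ketone collapses quickly by proton shift to the plain α-methoxy ketone, and an electron-rich benzaldehyde such as 9 is a poor trap. The ketone of A1 is flanked by two ortho oxygens. A1 needs the ring A acid chloride and diazomethane, which costs back the steps saved. In A2 the carbinol carbon has the configuration opposite to what a retentive closure needs, so ring C must be closed by an invertive Mitsunobu displacement at an electron-rich benzylic carbinol, where ionisation and elimination to the chalcone compete.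
- Comparison: against the shorter endgame, the chosen plan forms ring C and C2 in the same step, so no stereocentre is inverted afterwards and C3 is set on a closed ring by substrate control.

**Alternative 2:** The cut is O1–C8a. Forward, Ag2O oxidises the catechol of open-chain anti aldol A3 to the 5,6-quinone, the C2 hydroxyl adds to C8a in a 6-endo conjugate addition, and tautomerisation gives A4, the 3'-O-benzyl ether of the target.
- Merits: both stereocentres are in place before closure and C2 keeps its configuration because only an O–H bond is broken. Ring A needs no oxygen at C8a, no symmetric phenol and no late 5-O-demethylation. A4 is one hydrogenolysis from 21. In protecting-group economy and endgame length this road is better.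
- Weak points: the cyclised catechol is more electron-rich than A3 and is oxidised further, by Ag2O or by redox exchange with unreacted quinone. The quinone has other electrophilic sites (C8, and C7 with loss of methanol). Ag2O is basic enough to threaten retro-aldol cleavage and C3 epimerisation of a β-hydroxy-α-methoxy ketone. The enantioselective anti aldol that makes A3 is itself an unsolved sub-problem.
- Comparison: the chosen plan pays with a longer endgame, but its ring-forming step is an established way to 2-arylchromans, whereas the oxidative closure has little support on a substrate of this kind.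

**Alternative 3:** The cut is C3–C4. Forward, SmI2 reduces the aryl aldehyde of dialdehyde A5 to a ketyl, which adds to the aliphatic aldehyde and closes ring C as cis-3,4-diol A6.
- Merits: the C3 oxygen arrives with the ring closure, chelation favours the cis diol, and A6 maps onto 19 by one benzylic oxidation.
- Weak points: A5 is an α-aryloxy-α-aryl acetaldehyde. Its C2–H is benzylic, α to an aldehyde and α to an aryloxy group, so C2 would racemise by enolisation. SmI2 can also cleave the α-aryloxy bond reductively. The hindered O1–C2 ether would have to be made in enantioenriched form beforehand, and C2 would have to control C3 in the pinacol step.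
- Comparison: after the key step this road is about as long as the chosen one (oxidation, methylation, unmasking), so it offers no gain in step economy. The chosen plan never carries a stereocentre α to an aldehyde.

Key step: step 7

Assumption: the sense of induction of the chiral acid in step 7 cannot be predicted with certainty for this substrate pair; the route is written for the catalyst enantiomer that gives the (2S,4S) adduct in a trial run.

## Route

Step 1
Reactants: 1 syringaldehyde
Product: 2 4-(benzyloxy)-3,5-dimethoxybenzaldehyde
Conditions: BnBr, K2CO3, DMF, 60 °C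
Reagents that add atoms: benzyl bromide, BrCc1ccccc1
Why: Williamson ether synthesis; the acidic, hindered 4-OH is benzylated cleanly under carbonate conditions and the aldehyde is inert.

Step 2
Reactants: 2 4-(benzyloxy)-3,5-dimethoxybenzaldehyde
Product: 4 4-(benzyloxy)-3,5-dimethoxyphenol, via 4-(benzyloxy)-3,5-dimethoxyphenyl formate 3 (not isolated)
Conditions: mCPBA, CH2Cl2, 25 °C; then K2CO3, MeOH, 25 °C
Reagents that add atoms: mCPBA, OOC(=O)c1cccc(Cl)c1
Why: Baeyer–Villiger (Dakin-type) oxidation; the electron-rich aryl group migrates in the Criegee adduct to give formate 3, which is methanolysed in the same flask, and the ethers are inert to the peracid.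

Step 3
Reactants: 4 4-(benzyloxy)-3,5-dimethoxyphenol
Product: 5 3-(benzyloxy)-6-hydroxy-2,4-dimethoxybenzaldehyde
Conditions: MgCl2, Et3N, (CH2O)n, THF, reflux
Reagents that add atoms: paraformaldehyde (formaldehyde), C=O
Why: Magnesium-mediated ortho-formylation (Casnati–Skattebøl); the magnesium phenoxide delivers formaldehyde to the ortho carbon and the benzylic alkoxide is oxidised by a second formaldehyde. The two free ring positions of 4 are equivalent by symmetry, so only one aldehyde can form.

Step 4
Reactants: 5 3-(benzyloxy)-6-hydroxy-2,4-dimethoxybenzaldehyde; 6 trimethyl orthoformate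
Product: 7 4-(benzyloxy)-2-(dimethoxymethyl)-3,5-dimethoxyphenol
Conditions: HC(OMe)3, MeOH, PPTS (cat.), 25 °C; Et3N quench, filtration through basic alumina
Reagents that add atoms: none
Why: Acid-catalysed acetalisation driven by the orthoformate as water scavenger. The amine quench and the avoidance of silica are needed because the acetal of this electron-rich salicylaldehyde ionises easily; the material is used directly in step 7.

Step 5
Reactants: 8 3-hydroxy-4,5-dimethoxybenzaldehyde
Product: 9 3-(benzyloxy)-4,5-dimethoxybenzaldehyde
Conditions: BnBr, K2CO3, DMF, 60 °C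
Reagents that add atoms: benzyl bromide, BrCc1ccccc1
Why: Williamson ether synthesis on the only free phenol.

Step 6
Reactants: 9 3-(benzyloxy)-4,5-dimethoxybenzaldehyde; 10 methyltriphenylphosphonium bromide
Product: 12 1-(benzyloxy)-5-ethenyl-2,3-dimethoxybenzene (3-benzyloxy-4,5-dimethoxystyrene), via methylenetriphenylphosphorane 11 (not isolated)
Conditions: KOtBu, THF, 0 → 25 °C
Reagents that add atoms: none
Why: Wittig methylenation with the non-stabilised ylide 11; a terminal alkene raises no stereochemical question.

Step 7
Reactants: 7 4-(benzyloxy)-2-(dimethoxymethyl)-3,5-dimethoxyphenol; 12 3-benzyloxy-4,5-dimethoxystyrene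
Product: 14 (2S,4S)-6-(benzyloxy)-2-[3-(benzyloxy)-4,5-dimethoxyphenyl]-4,5,7-trimethoxychromane (2,4-cis), via 4-methoxy o-quinone methide 13 (not isolated)
Conditions: 3,3'-bis(2,4,6-triisopropylphenyl)-BINOL N-triflylphosphoramide (10 mol%, enantiomer chosen for the required face of 13), 12 (2 equiv), 5 Å MS, toluene, −20 °C, slow addition of 7
Reagents that add atoms: none
Why: The chiral acid protonates one acetal oxygen of 7 and methanol is lost to the sieves, giving quinone methide 13 as its O-protonated, phenol-conjugated methoxycarbenium form, held by the chiral phosphoramide anion through an ion pair and a hydrogen bond to the phenolic OH. The terminal carbon of styrene 12 (C3) attacks C4, and the benzylic cation developing at C2, stabilised by ring B, is captured by O1 in an asynchronous inverse-electron-demand hetero-Diels–Alder reaction. The closest known reaction type is the Brønsted acid-catalysed [4+2] cycloaddition of o-quinone methides generated in situ with styrenes, known from salicylaldehyde acetals with achiral acids and from o-hydroxybenzyl alcohols with chiral phosphoric acids and N-triflylphosphoramides. Ring C is closed in this intermolecular [4+2] mode: the four-atom oxa-diene O1–C8a–C4a–C4 adds across C3–C2, and O1–C2 bond formation completes the six-membered ring. C2 is controlled by the catalyst, whose anion blocks one face of the bound cation and orients the styrene; C4 follows from the endo approach of the aryl group (2,4-cis) and is erased later. Regiochemistry (aryl at C2) is secured by the polarity of the styrene. The step also needs chemoselectivity against Friedel–Crafts attack of the cation on the free C8 position of ring A and against cationic oligomerisation of 12, which excess styrene, slow addition of 7 and low temperature are meant to secure. The cis isomer must be separated from any trans isomer before C4 is erased, because a trans adduct formed on the same face of 13 would carry the opposite configuration at C2.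

Step 8
Reactants: 14 (2S,4S)-6-(benzyloxy)-2-[3-(benzyloxy)-4,5-dimethoxyphenyl]-4,5,7-trimethoxychromane
Product: 15 (2S)-6-(benzyloxy)-2-[3-(benzyloxy)-4,5-dimethoxyphenyl]-5,7-dimethoxychroman-4-ol (mixture of C4 epimers)
Conditions: TsOH·H2O (cat.), THF/H2O 3:1, high dilution, 25 °C
Reagents that add atoms: water, O
Why: SN1 solvolysis; the C4 ether ionises to a cation stabilised by O1 and the 5- and 7-methoxy groups and is captured by the large excess of water. Dilution suppresses C4–C8 coupling between flavan units and elimination; C2 is not involved and the C4 configuration does not matter.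

Step 9
Reactants: 15 (2S)-6-(benzyloxy)-2-[3-(benzyloxy)-4,5-dimethoxyphenyl]-5,7-dimethoxychroman-4-ol
Product: 16 (2S)-6-(benzyloxy)-2-[3-(benzyloxy)-4,5-dimethoxyphenyl]-5,7-dimethoxychroman-4-one
Conditions: Dess–Martin periodinane, NaHCO3, CH2Cl2, 0 → 25 °C
Reagents that add atoms: none
Why: Dess–Martin oxidation of a secondary benzylic alcohol; both C4 epimers converge on the ketone, and the buffered, non-basic medium avoids the ring opening that would racemise C2.

Step 10
Reactants: 16 (2S)-6-(benzyloxy)-2-[3-(benzyloxy)-4,5-dimethoxyphenyl]-5,7-dimethoxychroman-4-one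
Product: 19 (2R,3R)-6-(benzyloxy)-2-[3-(benzyloxy)-4,5-dimethoxyphenyl]-3-hydroxy-5,7-dimethoxychroman-4-one, via trimethylsilyl enol ether 17 (not isolated), via silyloxy epoxide 18 (not isolated)
Conditions: TMSOTf, Et3N, CH2Cl2, −20 → 0 °C, cold NaHCO3 wash; then DMDO, acetone/CH2Cl2, −40 °C; then 1 M HCl, THF, 0 °C
Reagents that add atoms: dimethyldioxirane, CC1(C)OO1 (the C3 oxygen); trimethylsilyl triflate, C[Si](C)(C)OS(=O)(=O)C(F)(F)F (silyl group of 17 and 18 only)
Why: Rubottom oxidation; soft enolisation gives enol ether 17 without a free enolate that could expel O1 and racemise C2. DMDO epoxidises 17 on the face opposite the adjacent C2 aryl group, and acid opening of epoxide 18 at C4 keeps the new C3–O bond, so the hydroxyl ends trans to the aryl group. This is also the more stable diequatorial isomer.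

Step 11
Reactants: 19 (2R,3R)-6-(benzyloxy)-2-[3-(benzyloxy)-4,5-dimethoxyphenyl]-3-hydroxy-5,7-dimethoxychroman-4-one
Product: 20 (2R,3R)-6-(benzyloxy)-2-[3-(benzyloxy)-4,5-dimethoxyphenyl]-3,5,7-trimethoxychroman-4-one
Conditions: MeI, Ag2O, 4 Å MS, CH2Cl2, 25–40 °C, dark
Reagents that add atoms: iodomethane, CI
Why: Purdie methylation; Ag2O activates MeI and takes up HI without generating an enolate, the classical way to O-methylate α-hydroxy ketones, so C2 and C3 are not disturbed.

Step 12
Reactants: 20 (2R,3R)-6-(benzyloxy)-2-[3-(benzyloxy)-4,5-dimethoxyphenyl]-3,5,7-trimethoxychroman-4-one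
Product: 21 (2R,3R)-5,6-dihydroxy-2-(3-hydroxy-4,5-dimethoxyphenyl)-3,7-dimethoxychroman-4-one
Conditions: BCl3, C6HMe5, CH2Cl2, −78 → 0 °C; MeOH quench, dilute HCl work-up under argon
Reagents that add atoms: none
Why: BCl3 cleaves both aryl benzyl ethers at low temperature, with pentamethylbenzene as a non-basic scavenger of the benzyl cation. On warming, boron chelated between the C4 carbonyl and O5 removes the peri methyl group, while the methoxy groups at C7, C3, C4' and C5' lack such a six-membered chelate. The conditions are non-basic, so the stereocentres and the catechol are safe.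

## Compound list

1 | syringaldehyde (4-hydroxy-3,5-dimethoxybenzaldehyde) | COc1cc(C=O)cc(OC)c1O | starting material
2 | 4-(benzyloxy)-3,5-dimethoxybenzaldehyde | COc1cc(C=O)cc(OC)c1OCc1ccccc1 | intermediate
3 | 4-(benzyloxy)-3,5-dimethoxyphenyl formate | COc1cc(OC=O)cc(OC)c1OCc1ccccc1 | intermediate (not isolated)
4 | 4-(benzyloxy)-3,5-dimethoxyphenol | COc1cc(O)cc(OC)c1OCc1ccccc1 | intermediate
5 | 3-(benzyloxy)-6-hydroxy-2,4-dimethoxybenzaldehyde | COc1cc(O)c(C=O)c(OC)c1OCc1ccccc1 | intermediate
6 | trimethyl orthoformate | COC(OC)OC | starting material
7 | 4-(benzyloxy)-2-(dimethoxymethyl)-3,5-dimethoxyphenol | COC(OC)c1c(O)cc(OC)c(OCc2ccccc2)c1OC | intermediate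
8 | 3-hydroxy-4,5-dimethoxybenzaldehyde | COc1cc(C=O)cc(O)c1OC | starting material
9 | 3-(benzyloxy)-4,5-dimethoxybenzaldehyde | COc1cc(C=O)cc(OCc2ccccc2)c1OC | intermediate
10 | methyltriphenylphosphonium bromide | C[P+](c1ccccc1)(c1ccccc1)c1ccccc1.[Br-] | starting material
11 | methylenetriphenylphosphorane | C=P(c1ccccc1)(c1ccccc1)c1ccccc1 | intermediate (not isolated)
12 | 1-(benzyloxy)-5-ethenyl-2,3-dimethoxybenzene (3-benzyloxy-4,5-dimethoxystyrene) | C=Cc1cc(OCc2ccccc2)c(OC)c(OC)c1 | intermediate
13 | 4-(benzyloxy)-3,5-dimethoxy-6-(methoxymethylidene)cyclohexa-2,4-dien-1-one (4-methoxy o-quinone methide, reacting as its protonated form) | COC=C1C(=O)C=C(OC)C(OCc2ccccc2)=C1OC | intermediate (not isolated)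
14 | (2S,4S)-6-(benzyloxy)-2-[3-(benzyloxy)-4,5-dimethoxyphenyl]-4,5,7-trimethoxychromane (2,4-cis) | COc1cc2c(c(OC)c1OCc3ccccc3)[C@@H](OC)C[C@@H](c3cc(OCc4ccccc4)c(OC)c(OC)c3)O2 | intermediate
15 | (2S)-6-(benzyloxy)-2-[3-(benzyloxy)-4,5-dimethoxyphenyl]-5,7-dimethoxychroman-4-ol, mixture of C4 epimers | COc1cc2c(c(OC)c1OCc3ccccc3)C(O)C[C@@H](c3cc(OCc4ccccc4)c(OC)c(OC)c3)O2 | intermediate
16 | (2S)-6-(benzyloxy)-2-[3-(benzyloxy)-4,5-dimethoxyphenyl]-5,7-dimethoxychroman-4-one | COc1cc2c(c(OC)c1OCc3ccccc3)C(=O)C[C@@H](c3cc(OCc4ccccc4)c(OC)c(OC)c3)O2 | intermediate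
17 | (2S)-6-(benzyloxy)-2-[3-(benzyloxy)-4,5-dimethoxyphenyl]-5,7-dimethoxy-4-(trimethylsilyloxy)-2H-chromene | COc1cc2c(c(OC)c1OCc3ccccc3)C(O[Si](C)(C)C)=C[C@@H](c3cc(OCc4ccccc4)c(OC)c(OC)c3)O2 | intermediate (not isolated)
18 | 3,4-epoxide of 17, oxirane oxygen on the face opposite the C2 aryl group, trimethylsilyloxy group at C4 | COc1cc2c(c(OC)c1OCc3ccccc3)[C@]4(O[Si](C)(C)C)O[C@@H]4[C@@H](c3cc(OCc5ccccc5)c(OC)c(OC)c3)O2 | intermediate (not isolated)
19 | (2R,3R)-6-(benzyloxy)-2-[3-(benzyloxy)-4,5-dimethoxyphenyl]-3-hydroxy-5,7-dimethoxychroman-4-one (2,3-trans) | COc1cc2c(c(OC)c1OCc3ccccc3)C(=O)[C@H](O)[C@@H](c3cc(OCc4ccccc4)c(OC)c(OC)c3)O2 | intermediate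
20 | (2R,3R)-6-(benzyloxy)-2-[3-(benzyloxy)-4,5-dimethoxyphenyl]-3,5,7-trimethoxychroman-4-one | COc1cc2c(c(OC)c1OCc3ccccc3)C(=O)[C@H](OC)[C@@H](c3cc(OCc4ccccc4)c(OC)c(OC)c3)O2 | intermediate
21 | (2R,3R)-5,6-dihydroxy-2-(3-hydroxy-4,5-dimethoxyphenyl)-3,7-dimethoxychroman-4-one | COc1cc2c(c(O)c1O)C(=O)[C@H](OC)[C@@H](c1cc(O)c(OC)c(OC)c1)O2 | target

## Step count and least certain steps

Total: 12 steps. Longest linear sequence: 10 steps (steps 1–4 and 7–12, from syringaldehyde 1); the ring B branch (steps 5 and 6) joins at step 7.

**Step 7 (key step).** The most likely failure is weak enantiofacial discrimination: the stabilised methoxycarbenium ion may react outside a tight ion pair, or an uncatalysed pathway may compete. Friedel–Crafts attack at C8 of ring A and incomplete removal of a trans adduct would lower yield and optical purity further. Fallback, setting out from 7 and 12: the same cycloaddition is run with an achiral acid (TfOH cat., CH2Cl2, 0 °C) to give racemic cis-4-methoxyflavan F1. Hydrolysis as in step 8 gives racemic flavan-4-ol F2, and Dess–Martin oxidation as in step 9 gives racemic flavanone F3. Kinetic resolution by asymmetric transfer hydrogenation (RuCl[(R,R)-TsDPEN](p-cymene), HCO2H/Et3N, run past half conversion) then reduces the (2R)-ketone to (2R,4R)-cis-flavan-4-ol F4 and leaves the (2S)-ketone. The catalyst antipode that consumes the (2R)-ketone is expected to be the (R,R)-complex by analogy with simple aryl ketones and is to be confirmed. The route is rejoined at 16.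

**Step 4.** The acetal may lose methanol on concentration through ionisation by traces of acid, after which the quinone methide oligomerises, or it may revert to the hydrogen-bonded aldehyde with moisture. Fallback, setting out from 5: the phenol is silylated (TBSCl, imidazole, DMF) to give 3-(benzyloxy)-6-(tert-butyldimethylsilyloxy)-2,4-dimethoxybenzaldehyde F5. Acetalisation (HC(OMe)3, PPTS cat., MeOH) gives its dimethyl acetal F6, which has no free phenol, cannot form a quinone methide and can be purified. Bu4NF in THF at 0 °C then frees the phenol under basic conditions in which the acetal is inert, and the solution of 7 obtained after neutral work-up goes directly into step 7.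

**Step 10.** Ring opening during enolisation (β-elimination of O1 to the chalcone, with loss of configuration at C2) or insufficient facial selectivity in the epoxidation are the main dangers; oxidation of the electron-rich rings by excess DMDO is a lesser one. Fallback, setting out from 15: acid-catalysed dehydration (PPTS cat., toluene, 4 Å MS, 60 °C) gives (2S)-flav-3-ene F7. Dihydroxylation with catalytic OsO4 and N-methylmorpholine N-oxide on the face opposite the C2 aryl group gives 2,3-trans-3,4-cis-diol F8, which has the same structure as A6. Selective oxidation of the benzylic C4 hydroxyl with DDQ in dioxane returns to the route at 19.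

**Step 12.** Selectivity among the methyl ethers may be lost at the temperature needed for the 5-O-demethylation (the central 4'-methoxy group of ring B and the 3-methoxy group next to the carbonyl are the candidates). C-benzylation of the electron-rich rings is possible if cation scavenging is incomplete, and the catechol may oxidise during work-up. Fallback, setting out from 20: hydrogenolysis (H2, Pd/C, EtOAc, 25 °C) removes both benzyl groups without cationic intermediates and gives (2R,3R)-6-hydroxy-2-(3-hydroxy-4,5-dimethoxyphenyl)-3,5,7-trimethoxychroman-4-one F9. Chelation-controlled demethylation with MgI2 etherate in THF, a milder Lewis acid that acts only on the methoxy group peri to the carbonyl, then gives 21.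

## Further compounds

F1 | step 7 | racemic 2,4-cis-6-(benzyloxy)-2-[3-(benzyloxy)-4,5-dimethoxyphenyl]-4,5,7-trimethoxychromane | COc1cc2c(c(OC)c1OCc3ccccc3)C(OC)CC(c3cc(OCc4ccccc4)c(OC)c(OC)c3)O2
F2 | step 7 | racemic 6-(benzyloxy)-2-[3-(benzyloxy)-4,5-dimethoxyphenyl]-5,7-dimethoxychroman-4-ol (C4 epimers) | COc1cc2c(c(OC)c1OCc3ccccc3)C(O)CC(c3cc(OCc4ccccc4)c(OC)c(OC)c3)O2
F3 | step 7 | racemic 6-(benzyloxy)-2-[3-(benzyloxy)-4,5-dimethoxyphenyl]-5,7-dimethoxychroman-4-one | COc1cc2c(c(OC)c1OCc3ccccc3)C(=O)CC(c3cc(OCc4ccccc4)c(OC)c(OC)c3)O2
F4 | step 7 | (2R,4R)-6-(benzyloxy)-2-[3-(benzyloxy)-4,5-dimethoxyphenyl]-5,7-dimethoxychroman-4-ol (2,4-cis) | COc1cc2c(c(OC)c1OCc3ccccc3)[C@H](O)C[C@H](c3cc(OCc4ccccc4)c(OC)c(OC)c3)O2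
F5 | step 4 | 3-(benzyloxy)-6-(tert-butyldimethylsilyloxy)-2,4-dimethoxybenzaldehyde | COc1cc(O[Si](C)(C)C(C)(C)C)c(C=O)c(OC)c1OCc1ccccc1
F6 | step 4 | [4-(benzyloxy)-2-(dimethoxymethyl)-3,5-dimethoxyphenoxy](tert-butyl)dimethylsilane | COC(OC)c1c(O[Si](C)(C)C(C)(C)C)cc(OC)c(OCc2ccccc2)c1OC
F7 | step 10 | (2S)-6-(benzyloxy)-2-[3-(benzyloxy)-4,5-dimethoxyphenyl]-5,7-dimethoxy-2H-chromene | COc1cc2c(c(OC)c1OCc3ccccc3)C=C[C@@H](c3cc(OCc4ccccc4)c(OC)c(OC)c3)O2
F8 | step 10 | (2R,3S,4S)-6-(benzyloxy)-2-[3-(benzyloxy)-4,5-dimethoxyphenyl]-5,7-dimethoxychromane-3,4-diol (2,3-trans-3,4-cis) | COc1cc2c(c(OC)c1OCc3ccccc3)[C@H](O)[C@H](O)[C@@H](c3cc(OCc4ccccc4)c(OC)c(OC)c3)O2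
F9 | step 12 | (2R,3R)-6-hydroxy-2-(3-hydroxy-4,5-dimethoxyphenyl)-3,5,7-trimethoxychroman-4-one | COc1cc2c(c(OC)c1O)C(=O)[C@H](OC)[C@@H](c1cc(O)c(OC)c(OC)c1)O2
A1 | alternative 1 | 4-(benzyloxy)-2-(2-diazoacetyl)-3,5-dimethoxyphenyl acetate | CC(=O)Oc1cc(OC)c(OCc2ccccc2)c(OC)c1C(=O)C=[N+]=[N-]
A2 | alternative 1 | 4-(benzyloxy)-2-{(2R,3S)-3-[3-(benzyloxy)-4,5-dimethoxyphenyl]-3-hydroxy-2-methoxypropanoyl}-3,5-dimethoxyphenyl acetate (syn aldol) | CC(=O)Oc1cc(OC)c(OCc2ccccc2)c(OC)c1C(=O)[C@H](OC)[C@H](c1cc(OCc2ccccc2)c(OC)c(OC)c1)O
A3 | alternative 2 | (2R,3R)-3-[3-(benzyloxy)-4,5-dimethoxyphenyl]-1-(2,3-dihydroxy-4-methoxyphenyl)-3-hydroxy-2-methoxypropan-1-one (anti aldol) | COc1ccc(C(=O)[C@H](OC)[C@H](O)c2cc(OCc3ccccc3)c(OC)c(OC)c2)c(O)c1O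
A4 | alternative 2 | (2R,3R)-2-[3-(benzyloxy)-4,5-dimethoxyphenyl]-5,6-dihydroxy-3,7-dimethoxychroman-4-one | COc1cc2c(c(O)c1O)C(=O)[C@H](OC)[C@@H](c1cc(OCc3ccccc3)c(OC)c(OC)c1)O2
A5 | alternative 3 | (2R)-2-[3-(benzyloxy)-4,5-dimethoxyphenyl]-2-[4-(benzyloxy)-2-formyl-3,5-dimethoxyphenoxy]acetaldehyde | COc1cc(O[C@@H](C=O)c2cc(OCc3ccccc3)c(OC)c(OC)c2)c(C=O)c(OC)c1OCc1ccccc1
A6 | alternative 3 | (2R,3S,4S)-6-(benzyloxy)-2-[3-(benzyloxy)-4,5-dimethoxyphenyl]-5,7-dimethoxychromane-3,4-diol (2,3-trans-3,4-cis) | COc1cc2c(c(OC)c1OCc3ccccc3)[C@H](O)[C@H](O)[C@@H](c3cc(OCc4ccccc4)c(OC)c(OC)c3)O2
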